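I follow one ratio, the split number: solid substrate lost to self-condensation at the full charge, over its fastest dissolution into an empty solution, 5.49.

solid substrate 0.021 M; reagent 1.00 equiv; time 1.5 h

    2 dissolved substrate → side product (k1 = 4.30 M⁻¹ min⁻¹)
    2 solid substrate → self-condensation product (k2 = 3.34 M⁻¹ min⁻¹)
    solid substrate ⇌ dissolved substrate, rate k3*(cs3 - [dissolved substrate]) while solid is left; crystals form when [dissolved substrate] > cs3 (cs3 = 8.0 mM, k3 = 0.0671 min⁻¹)
    dissolved substrate + reagent → target (k4 = 136 M⁻¹ min⁻¹)

- amount of target at 1.5 h, in percent of the solid substrate charged
- concentration of dissolved substrate in solution at 1.5 h, in percent of saturation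

With reagent as charged, reagent takes dissolved substrate with a half-life of 0.24 min, shorter than the run, so I treat that step as instantaneous. Dissolution then runs at its ceiling of 0.537 mM min⁻¹. That is far below what reagent could take from a saturated solution, so dissolution is the rate-limiting step to target. At that ceiling and with reagent as charged, I reckon dissolved substrate near 2.35% of saturation.

Of the solid leaving at any moment, the fraction entering solution is one over one plus the split number times the squared fraction of solid left. That gives 15.4% at full charge, 42.1% at half charge, and 100% at the end. Weighting these 1, 4, 1 by Simpson's rule, I expect a share of 47.3% to become target.

Now the settings, by hand. The charge enters the split number squared, so a thinner flask keeps a larger share. Reagent is charged at 1.00 equiv, so I expect 52.7% of it to stay unused. Time: I reckon the solid lasts 18.5 min, shorter than the run, so I expect target to stop growing early. The last dissolved substrate then falls with a half-life of 0.461 min, much shorter than the remaining time, so I expect saturation near zero.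

The forecast gives 49% (45% to 53%) and 0% of saturation (at most 0.01%): “Self-condensation of the solid far outruns dissolution”. My share is lower, at 47.3%.

The flask gives 49.3% of target and 0% of saturation. Target already stands at 49.3% after 0.375 h. With half the dissolution coefficient, the split number rises to 11.0, and the same Simpson weighting gives 35.8%. That flask gives 38.4%.

The rate constants are assumed; the run is a simulation.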